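**Retrosynthetic overview**

- Ring numbering used throughout: C1 is the carbinol carbon bearing C7H2OBz, then C2=C3, C4 (OBz), C5 (OH), C6 (OH).
- The feature the strategy rests on: if the C5 and C6 oxygens are replaced by a C5=C6 double bond, the carbocycle becomes a trans-1,4-dioxygenated cyclohexa-2,5-diene with a mirror plane through C7, C1 and C4, so the precursor is an achiral meso compound.
- Last disconnection: the C5–OH bond, formed with inversion when the C4 benzoate opens a C5–C6 epoxide that lies cis to the C1 hydroxyl. The epoxide (C5–O and C6–O) comes from hydroxyl-directed, ligand-controlled epoxidation of one of the two enantiotopic alkenes of the meso diene.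
- The meso diene comes from 4-hydroxybenzyl alcohol by C7 benzoylation, oxidative dearomatisation to the para-quinol, 1,2-reduction and C4 benzoylation.
- Ring order: the six-membered carbocycle is the arene of the starting phenol. The only rings formed are the oxirane (step 5) and a transient dioxolanylium ring (step 6).

Key step: step 5

Assumption: the sense of alkene selection by the bishydroxamic acid catalyst on this cyclic dienol cannot be assigned with certainty by analogy. The route is written with the (R,R)-ligand; the (S,S)-ligand is used instead if a first trial gives the antipode of 8.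

**Route**

Step 1
Reactants: 1 4-hydroxybenzyl alcohol; 2 benzoic acid
Product: 3 4-hydroxybenzyl benzoate
Conditions: PPh3 (1.2 equiv), DIAD (1.2 equiv), THF, 0 °C to rt
Reagents that add atoms: benzoic acid (2), O=C(O)c1ccccc1
Why: Mitsunobu esterification, in which the benzylic alcohol is activated as its oxyphosphonium salt and displaced by benzoate, the only pronucleophile acidic enough (pKa about 4 against about 10 for the phenol) to be deprotonated by the betaine, so the phenol should stay free; no stereocentre is formed.

Step 2
Reactants: 3 4-hydroxybenzyl benzoate
Product: 4 (1-hydroxy-4-oxocyclohexa-2,5-dien-1-yl)methyl benzoate (para-quinol benzoate, achiral)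
Conditions: PhI(OAc)2 (1.1 equiv), MeCN/H2O 3:1, 0 °C
Reagents that add atoms: water, O
Why: Oxidative dearomatisation by trivalent iodine, in which ligand exchange of the phenol on PhI(OAc)2 and loss of iodobenzene give a para-delocalised cation that water captures at the substituted carbon; because C7 is already acylated, no free 1,2-diol is exposed to the oxidant and glycol cleavage to benzoquinone is avoided.

Step 3
Reactants: 4 (1-hydroxy-4-oxocyclohexa-2,5-dien-1-yl)methyl benzoate
Product: 5 trans-(1,4-dihydroxycyclohexa-2,5-dien-1-yl)methyl benzoate (C1-OH and C4-OH on opposite faces, achiral)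
Conditions: NaBH4, CeCl3·7H2O, MeOH, −78 °C; pH 7 phosphate buffer work-up; chromatography on Et3N-washed silica
Reagents that add atoms: none
Why: Luche reduction should give clean 1,2-reduction of the cross-conjugated dienone, with hydride expected to add to the carbonyl face syn to the C1 hydroxyl (the smaller, metal-bound oxygen substituent, anti to CH2OBz), which places the new C4 hydroxyl trans to the C1 hydroxyl; the cis isomer is removed by chromatography.

Step 4
Reactants: 5 trans-(1,4-dihydroxycyclohexa-2,5-dien-1-yl)methyl benzoate; 6 benzoyl chloride
Product: 7 trans-[4-(benzoyloxy)-1-hydroxycyclohexa-2,5-dien-1-yl]methyl benzoate (meso; C1-OH and C4-OBz on opposite faces)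
Conditions: BzCl (1.1 equiv), pyridine, DMAP (cat.), CH2Cl2, 0 °C
Reagents that add atoms: benzoyl chloride (6), O=C(Cl)c1ccccc1
Why: DMAP-catalysed acylation is selective for the secondary C4 hydroxyl over the hindered tertiary C1 hydroxyl and proceeds with retention at C4, giving the meso diene; excess base keeps the acid-labile bis-allylic carbinol from aromatising.

Step 5
Reactants: 7 trans-[4-(benzoyloxy)-1-hydroxycyclohexa-2,5-dien-1-yl]methyl benzoate
Product: 8 [(1S,2S,5R,6S)-5-(benzoyloxy)-2-hydroxy-7-oxabicyclo[4.1.0]hept-3-en-2-yl]methyl benzoate (C5–C6 epoxide cis to the C1 hydroxyl, C4 benzoate on the other face)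
Conditions: Hf(OtBu)4 (10 mol%), (R,R)-bishydroxamic acid ligand [(1R,2R)-N,N'-dihydroxy-N,N'-bis(2,2-diphenylacetyl)cyclohexane-1,2-diamine] (12 mol%), cumene hydroperoxide (1.2 equiv), DMPU, 4 Å MS, toluene, 0 °C
Reagents that add atoms: cumene hydroperoxide, CC(C)(OO)c1ccccc1
Why: The C1 hydroxyl exchanges onto the tetravalent hafnium centre of the Hf(OtBu)4–bishydroxamic acid complex, which also carries the cumyl peroxide, and the metal-bound peroxide oxygen is passed to the alkene within this template. The closest known reaction type is the metal–bishydroxamic acid catalysed asymmetric epoxidation of tertiary allylic alcohols, used here in the desymmetrising mode established for dialkenyl carbinols. The only ring closed is the oxirane, formed by concerted syn transfer of one oxygen to C5 and C6; no carbocycle is formed. The C1–O–Hf tether fixes the face (oxygen arrives cis to the C1 hydroxyl, reinforced by the C4 benzoate on the opposite face), so C5 and C6 are set relative to C1, while the C2-symmetric ligand pocket chooses C5=C6 over its mirror-image partner C2=C3, which fixes the absolute configuration and turns C1 and C4 into stereocentres (1S,4R,5S,6S in route numbering). The step needs enantiotopic-alkene selection, syn facial selection and mono-epoxidation: both alkenes are allylic to the one directing hydroxyl, and any epoxy alcohol of the wrong hand still holds the alkene the catalyst prefers and should be drained to the meso bis-epoxide, which should raise the enantiomeric purity of 8 as conversion proceeds.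

Step 6
Reactants: 8 [(1S,2S,5R,6S)-5-(benzoyloxy)-2-hydroxy-7-oxabicyclo[4.1.0]hept-3-en-2-yl]methyl benzoate
Product: 10 [(1S,4R,5S,6S)-4-(benzoyloxy)-1,5,6-trihydroxycyclohex-2-en-1-yl]methyl benzoate, via dioxolanylium zwitterion 9 (not isolated)
Conditions: BF3·OEt2 (1.2 equiv), CH2Cl2, −78 to −30 °C; then THF/H2O, −30 to 0 °C; aq. NaHCO3 work-up
Reagents that add atoms: water, O
Why: Lewis-acid activation of the oxirane lets the carbonyl oxygen of the trans-disposed C4 benzoate attack C5 from the face opposite the epoxide oxygen (anchimeric assistance, 5-exo, inversion at C5, C6–O untouched), which should outrun six-membered participation of the C7 benzoate at the neopentyl-like C6; water then adds to the cation and the orthoacid should collapse under kinetic, mildly acidic conditions to the ester on the pseudoaxial O4 and the free equatorial C5 hydroxyl, the usual preference of cis-fused 2-hydroxy-1,3-dioxolanes on six-membered rings.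

**Compound list**

1 | 4-hydroxybenzyl alcohol | OCc1ccc(O)cc1 | starting material
2 | benzoic acid | O=C(O)c1ccccc1 | starting material
3 | 4-hydroxybenzyl benzoate | O=C(OCc1ccc(O)cc1)c1ccccc1 | intermediate
4 | (1-hydroxy-4-oxocyclohexa-2,5-dien-1-yl)methyl benzoate | O=C(OCC1(O)C=CC(=O)C=C1)c1ccccc1 | intermediate
5 | trans-(1,4-dihydroxycyclohexa-2,5-dien-1-yl)methyl benzoate | O=C(OC[C@@]1(O)C=C[C@@H](O)C=C1)c1ccccc1 | intermediate
6 | benzoyl chloride | O=C(Cl)c1ccccc1 | starting material
7 | trans-[4-(benzoyloxy)-1-hydroxycyclohexa-2,5-dien-1-yl]methyl benzoate (meso) | O=C(OC[C@@]1(O)C=C[C@@H](OC(=O)c2ccccc2)C=C1)c1ccccc1 | intermediate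
8 | [(1S,2S,5R,6S)-5-(benzoyloxy)-2-hydroxy-7-oxabicyclo[4.1.0]hept-3-en-2-yl]methyl benzoate | O=C(OC[C@@]1(O)C=C[C@@H](OC(=O)c2ccccc2)[C@@H]2O[C@H]12)c1ccccc1 | intermediate
9 | cis-fused 2-phenyl-1,3-dioxolan-2-ylium ion bridging O4 and O5, with C6–O–BF3 alkoxide, free C1 hydroxyl and C7 benzoate (zwitterion) | O=C(OC[C@@]1(O)C=C[C@H]2O[C+](c3ccccc3)O[C@H]2[C@@H]1O[B-](F)(F)F)c1ccccc1 | intermediate (not isolated)
10 | [(1S,4R,5S,6S)-4-(benzoyloxy)-1,5,6-trihydroxycyclohex-2-en-1-yl]methyl benzoate | O=C(OC[C@@]1(O)C=C[C@@H](OC(=O)c2ccccc2)[C@@H](O)[C@@H]1O)c1ccccc1 | target

**Step count**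

Total steps: 6. Longest linear sequence: 6.

**Steps most likely to fail**

1. Step 5. The catalyst may discriminate poorly between the two enantiotopic alkenes, oxygen transfer at the hindered tertiary bis-allylic carbinol may be slow, or the Lewis-acidic metal may ionise the dienol and aromatise it. Fallback, from 7: substrate-directed epoxidation with VO(acac)2 (cat.) and tBuOOH in toluene at 0 °C (pentavalent vanadium alkylperoxide bound to the C1 hydroxyl) should give the syn-epoxy alcohol as a racemate, that is 8 together with its mirror image, [(1R,2R,5S,6R)-5-(benzoyloxy)-2-hydroxy-7-oxabicyclo[4.1.0]hept-3-en-2-yl]methyl benzoate F1. The enantiomers are separated by preparative chromatography on a chiral stationary phase, and the route is rejoined at 8. Stereocontrol then rests on the substrate (relative configuration) and on resolution (absolute configuration) instead of the catalyst.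

2. Step 6. The benzoyl group may end on O5 or scramble between O4 and O5 when the orthoacid collapses, the C7 benzoate may compete at C6, or the Lewis acid may trigger semipinacol rearrangement of the epoxy carbinol. Fallback, from 8: the oxirane is opened with BF3·OEt2 in CH2Cl2 at −78 °C as before, but the cation is quenched with MeOH/Et3N at −78 °C. This should give the neutral, isolable cyclic methyl orthobenzoate bridging O4 and O5 (free C1 and C6 hydroxyls, C7 benzoate, epimers at the orthoester carbon) F2. In a separate operation F2 is hydrolysed in 80% aqueous AcOH at rt, the standard kinetically controlled orthoester opening to the axial ester, and the route is rejoined at 10. Epoxide opening and acyl placement can then be optimised independently.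

3. Step 3. Hydride delivery may show poor facial selectivity so that the cis diol predominates, and the dienediol may lose water and aromatise on acidic contact. Fallback, from 4: the same reduction is run and the cis isomer, cis-(1,4-dihydroxycyclohexa-2,5-dien-1-yl)methyl benzoate F3, is isolated. F3 is treated with benzoic acid (2), PPh3 and DIAD in THF at 0 °C; this Mitsunobu esterification inverts C4 and leaves the tertiary hydroxyl untouched, so it should give the trans dibenzoate directly. The route is rejoined at 7, and step 4 is not needed for this material.

**Further compounds**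

F1 | step 5 | [(1R,2R,5S,6R)-5-(benzoyloxy)-2-hydroxy-7-oxabicyclo[4.1.0]hept-3-en-2-yl]methyl benzoate (enantiomer of 8) | O=C(OC[C@]1(O)C=C[C@H](OC(=O)c2ccccc2)[C@H]2O[C@@H]12)c1ccccc1
F2 | step 6 | cyclic methyl orthobenzoate bridging O4 and O5 (2-methoxy-2-phenyl-1,3-dioxolane cis-fused at C4–C5; free C1 and C6 hydroxyls, C7 benzoate; epimers at the orthoester carbon) | O=C(OC[C@@]1(O)C=C[C@H]2OC(OC)(c3ccccc3)O[C@H]2[C@@H]1O)c1ccccc1
F3 | step 3 | cis-(1,4-dihydroxycyclohexa-2,5-dien-1-yl)methyl benzoate | O=C(OC[C@@]1(O)C=C[C@H](O)C=C1)c1ccccc1
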